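**Strategy.** Everything rests on cutting the C2–C1′ bond between the γ-pyrone ring C and ring B. The key step exploits C2–H of the chromone: bonded to O1 and vinylogous to the C4 carbonyl, it is the most acidic C–H, so a TMP zinc amide metalates it selectively and reverses the native electrophilic polarity of C2. The chromon-2-ylzinc reagent is then cross-coupled in the same flask (Negishi) with the C1′–Br bond, para to O4′, of an enantiopure trans-benzodioxane, delivering the whole protected skeleton in one operation. The precursors are an unfunctionalised 5,7-bis(methoxymethoxy)chromone and a bromobenzodioxane made by Evans glycolate aldol and Ullmann ring closure.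

Key step: step 9

Remark: flavone locants are used for rings A, B and C (O1, C2–C4, C1′–C6′, with O3′ and O4′ the dioxane oxygens); the dioxane carbons carry benzodioxine locants C2 and C3. MOM = methoxymethyl, TIPS = triisopropylsilyl, TMP = 2,2,6,6-tetramethylpiperidide.

**Step 1**
Reactants: 1 2,4-dibromo-6-methoxyphenol; 2 bromoacetic acid
Product: 3 (2,4-dibromo-6-methoxyphenoxy)acetic acid
Conditions: NaOH (aq), 100 °C; then HCl (aq)
Reagents that add atoms: none
Why: Williamson ether synthesis, in which the phenoxide of 1 displaces bromide from bromoacetate by SN2 while the aryl bromides are inert to aqueous base.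

**Step 2**
Reactants: 3 (2,4-dibromo-6-methoxyphenoxy)acetic acid; 4 (S)-4-benzyl-1,3-oxazolidin-2-one
Product: 6 (4S)-4-benzyl-3-[(2,4-dibromo-6-methoxyphenoxy)acetyl]-1,3-oxazolidin-2-one, via mixed pivalic anhydride 5 (not isolated)
Conditions: PivCl, Et3N, THF, −20 °C; then 4, LiCl, −20 °C → rt
Reagents that add atoms: none
Why: N-acylation of the Evans auxiliary through a mixed anhydride, the lithium-activated oxazolidinone attacking the less hindered aryloxyacetyl carbonyl without touching the auxiliary stereocentre.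

**Step 3**
Reactants: 7 vanillin
Product: 8 3-methoxy-4-(methoxymethoxy)benzaldehyde
Conditions: MOMCl, iPr2NEt, CH2Cl2, 0 °C → rt
Reagents that add atoms: chloromethyl methyl ether (MOMCl), COCCl
Why: O-alkylation of the phenol to an acetal protecting group that should survive boron enolates, hydride, carbonate and organozinc reagents and fall in the final acid step.

**Step 4**
Reactants: 6 (4S)-4-benzyl-3-[(2,4-dibromo-6-methoxyphenoxy)acetyl]-1,3-oxazolidin-2-one; 8 3-methoxy-4-(methoxymethoxy)benzaldehyde
Product: 11 (4S)-4-benzyl-3-[(2S,3R)-2-(2,4-dibromo-6-methoxyphenoxy)-3-hydroxy-3-[3-methoxy-4-(methoxymethoxy)phenyl]propanoyl]-1,3-oxazolidin-2-one, via dibutylboron Z-enolate 9 (not isolated), via dibutylboron aldolate 10 (not isolated)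
Conditions: Bu2BOTf, Et3N, CH2Cl2, −78 → 0 °C; then 8, −78 → 0 °C; then pH 7 buffer, MeOH, H2O2 (30%), 0 °C
Reagents that add atoms: none
Why: Evans syn glycolate aldol, in which the Z-boron enolate reacts through a closed Zimmerman–Traxler chair with one enolate face shielded by the benzyl group of the (S)-auxiliary, so that C2 (S) and C3 (R) are set together as the syn pair that becomes the trans-(2R,3R) pair of the dioxane ring.

**Step 5**
Reactants: 11 aldol adduct
Product: 12 (1R,2R)-2-(2,4-dibromo-6-methoxyphenoxy)-1-[3-methoxy-4-(methoxymethoxy)phenyl]propane-1,3-diol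
Conditions: LiBH4, H2O (1.1 equiv), Et2O–THF, 0 °C
Reagents that add atoms: none
Why: reductive cleavage of the N-acyl oxazolidinone by hydride attack at the exocyclic carbonyl, which should give the primary alcohol without touching either stereocentre or the aryl bromides and return the auxiliary.

**Step 6**
Reactants: 12 diol
Product: 13 (1R,2R)-2-(2,4-dibromo-6-methoxyphenoxy)-1-[3-methoxy-4-(methoxymethoxy)phenyl]-3-[(triisopropylsilyl)oxy]propan-1-ol
Conditions: TIPSCl, imidazole, DMF, 0 °C → rt
Reagents that add atoms: chlorotriisopropylsilane (TIPSCl), CC(C)[Si](Cl)(C(C)C)C(C)C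
Why: selective silylation of the primary hydroxyl, the bulky silyl chloride discriminating against the secondary benzylic alcohol and the triisopropylsilyl group resisting 1,3-migration under the basic conditions of the next step.

**Step 7**
Reactants: 13 silyl ether
Product: 14 (2R,3R)-6-bromo-8-methoxy-3-[3-methoxy-4-(methoxymethoxy)phenyl]-2-{[(triisopropylsilyl)oxy]methyl}-2,3-dihydro-1,4-benzodioxine
Conditions: CuI (10 mol %), 1,10-phenanthroline (20 mol %), Cs2CO3, toluene, 110 °C
Reagents that add atoms: none
Why: intramolecular Ullmann-type C–O coupling, in which the caesium alkoxide bound to monovalent copper is delivered to the ortho C–Br bond to close the six-membered dioxane ring with retention at both stereocentres (no bond to them is broken), the untethered para C–Br bond being kept for step 9.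

**Step 8**
Reactants: 15 5,7-dihydroxy-4H-chromen-4-one
Product: 16 5,7-bis(methoxymethoxy)-4H-chromen-4-one
Conditions: NaH, MOMCl, DMF, 0 °C → rt
Reagents that add atoms: chloromethyl methyl ether (MOMCl), COCCl
Why: double O-alkylation of the sodium phenoxides (Williamson-type acetal protection), NaH being needed to break the hydrogen bond of the 5-OH to the C4 carbonyl.

**Step 9**
Reactants: 16 5,7-bis(methoxymethoxy)-4H-chromen-4-one; 14 bromobenzodioxane
Product: 18 2-[(2R,3R)-8-methoxy-3-[3-methoxy-4-(methoxymethoxy)phenyl]-2-{[(triisopropylsilyl)oxy]methyl}-2,3-dihydro-1,4-benzodioxin-6-yl]-5,7-bis(methoxymethoxy)-4H-chromen-4-one, via chromon-2-ylzinc chloride 17 (not isolated)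
Conditions: TMPZnCl·LiCl, THF, 25 °C; then 14, Pd(OAc)2 (2 mol %), 2-dicyclohexylphosphino-2′,6′-dimethoxybiphenyl (SPhos, 4 mol %), THF, 55 °C
Reagents that add atoms: none
Why: Deprotonative zincation then Negishi cross-coupling: the hindered amide TMPZnCl·LiCl, used without added Lewis acid, removes C2–H of 16, the most acidic C–H of ring C (vinylic, bonded to O1, vinylogous to C4=O), so that the natively electrophilic C2 becomes the nucleophilic carbon of zinc reagent 17. Zerovalent palladium formed from Pd(OAc)2 and SPhos inserts into the C6–Br bond of 14 (C1′ of ring B, para to O4′), and transmetalation from 17 followed by reductive elimination forges the C2–C1′ bond. The closest known reaction type is the TMP-zinc metalation of chromones at C2 followed by palladium-catalysed arylation to flavones. No ring is closed and no stereocentre is created; the (2R,3R) centres of 14 are spectators under these conditions, which are neither strongly basic nor acidic. The selectivity needed is metalation at C2 in preference to C3, C6 and C8, which the acidity of the O1-flanked C–H toward a mild zinc amide should secure, while the single C–Br bond of 14 fixes the site on ring B and the acetal, silyl ether and carbonyl groups tolerate the organozinc.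

**Step 10**
Reactants: 18 protected flavonolignan
Product: 19 5′-methoxyhydnocarpin
Conditions: HCl (3 M in MeOH), THF, 40 °C
Reagents that add atoms: none
Why: acid-catalysed transacetalisation of the three methoxymethyl ethers and methanolysis of the primary silyl ether in one global deprotection, the diequatorial trans-benzodioxane being expected to keep its (2R,3R) configuration under Brønsted acid.

**Compound list**

1 | 2,4-dibromo-6-methoxyphenol | COc1cc(Br)cc(Br)c1O | starting material
2 | bromoacetic acid | OC(=O)CBr | starting material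
3 | (2,4-dibromo-6-methoxyphenoxy)acetic acid | COc1cc(Br)cc(Br)c1OCC(=O)O | intermediate
4 | (S)-4-benzyl-1,3-oxazolidin-2-one | O=C1OC[C@H](Cc2ccccc2)N1 | starting material
5 | (2,4-dibromo-6-methoxyphenoxy)acetic pivalic anhydride | COc1cc(Br)cc(Br)c1OCC(=O)OC(=O)C(C)(C)C | intermediate (not isolated)
6 | (4S)-4-benzyl-3-[(2,4-dibromo-6-methoxyphenoxy)acetyl]-1,3-oxazolidin-2-one | COc1cc(Br)cc(Br)c1OCC(=O)N1[C@@H](Cc2ccccc2)COC1=O | intermediate
7 | vanillin (4-hydroxy-3-methoxybenzaldehyde) | COc1cc(C=O)ccc1O | starting material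
8 | 3-methoxy-4-(methoxymethoxy)benzaldehyde | COCOc1ccc(C=O)cc1OC | intermediate
9 | dibutylboron Z-enolate of 6 | COc1cc(Br)cc(Br)c1O/C=C(\OB(CCCC)CCCC)N1[C@@H](Cc2ccccc2)COC1=O | intermediate (not isolated)
10 | dibutylboron aldolate of 11 | COCOc1ccc(cc1OC)[C@@H](OB(CCCC)CCCC)[C@H](Oc1c(Br)cc(Br)cc1OC)C(=O)N1[C@@H](Cc2ccccc2)COC1=O | intermediate (not isolated)
11 | (4S)-4-benzyl-3-[(2S,3R)-2-(2,4-dibromo-6-methoxyphenoxy)-3-hydroxy-3-[3-methoxy-4-(methoxymethoxy)phenyl]propanoyl]-1,3-oxazolidin-2-one | COCOc1ccc(cc1OC)[C@@H](O)[C@H](Oc1c(Br)cc(Br)cc1OC)C(=O)N1[C@@H](Cc2ccccc2)COC1=O | intermediate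
12 | (1R,2R)-2-(2,4-dibromo-6-methoxyphenoxy)-1-[3-methoxy-4-(methoxymethoxy)phenyl]propane-1,3-diol | COCOc1ccc(cc1OC)[C@@H](O)[C@H](Oc1c(Br)cc(Br)cc1OC)CO | intermediate
13 | (1R,2R)-2-(2,4-dibromo-6-methoxyphenoxy)-1-[3-methoxy-4-(methoxymethoxy)phenyl]-3-[(triisopropylsilyl)oxy]propan-1-ol | COCOc1ccc(cc1OC)[C@@H](O)[C@H](Oc1c(Br)cc(Br)cc1OC)CO[Si](C(C)C)(C(C)C)C(C)C | intermediate
14 | (2R,3R)-6-bromo-8-methoxy-3-[3-methoxy-4-(methoxymethoxy)phenyl]-2-{[(triisopropylsilyl)oxy]methyl}-2,3-dihydro-1,4-benzodioxine | COCOc1ccc(cc1OC)[C@H]1Oc2cc(Br)cc(OC)c2O[C@@H]1CO[Si](C(C)C)(C(C)C)C(C)C | intermediate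
15 | 5,7-dihydroxy-4H-chromen-4-one | O=c1ccoc2cc(O)cc(O)c12 | starting material
16 | 5,7-bis(methoxymethoxy)-4H-chromen-4-one | COCOc1cc(OCOC)c2c(c1)occc2=O | intermediate
17 | [5,7-bis(methoxymethoxy)-4-oxo-4H-chromen-2-yl]zinc chloride, LiCl complex | COCOc1cc(OCOC)c2c(c1)oc([Zn]Cl)cc2=O.[Li+].[Cl-] | intermediate (not isolated)
18 | 2-[(2R,3R)-8-methoxy-3-[3-methoxy-4-(methoxymethoxy)phenyl]-2-{[(triisopropylsilyl)oxy]methyl}-2,3-dihydro-1,4-benzodioxin-6-yl]-5,7-bis(methoxymethoxy)-4H-chromen-4-one | COCOc1ccc(cc1OC)[C@H]1Oc2cc(-c3cc(=O)c4c(OCOC)cc(OCOC)cc4o3)cc(OC)c2O[C@@H]1CO[Si](C(C)C)(C(C)C)C(C)C | intermediate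
19 | 5′-methoxyhydnocarpin, 5,7-dihydroxy-2-[(2R,3R)-3-(4-hydroxy-3-methoxyphenyl)-2-(hydroxymethyl)-8-methoxy-2,3-dihydro-1,4-benzodioxin-6-yl]-4H-chromen-4-one | COc1cc([C@H]2Oc3cc(-c4cc(=O)c5c(O)cc(O)cc5o4)cc(OC)c3O[C@@H]2CO)ccc1O | target

**Step count.** Total: 10 steps. Longest linear sequence: 8 steps (steps 1, 2, 4, 5, 6, 7, 9, 10, from compound 1).

**Steps most likely to fail**

Step 9. The process at risk is metalation at a ring position other than C2, or slow coupling of the electron-rich bromide so that the zinc reagent is lost by protonation. The fallback exchanges the roles: ring B becomes the nucleophile, and ring C is carried partly saturated and aromatised afterwards. Setting out from 14, bromine–lithium exchange (n-BuLi, THF, −78 °C), B(OiPr)3 and mild aqueous work-up should give {(2R,3R)-8-methoxy-3-[3-methoxy-4-(methoxymethoxy)phenyl]-2-{[(triisopropylsilyl)oxy]methyl}-2,3-dihydro-1,4-benzodioxin-6-yl}boronic acid F1. Conjugate addition of F1 to chromone 16 under divalent palladium catalysis (Pd(OCOCF3)2, 2,2′-bipyridine, H2O, ClCH2CH2Cl, 60 °C) should give the flavanone 2-[(2R,3R)-8-methoxy-3-[3-methoxy-4-(methoxymethoxy)phenyl]-2-{[(triisopropylsilyl)oxy]methyl}-2,3-dihydro-1,4-benzodioxin-6-yl]-5,7-bis(methoxymethoxy)chroman-4-one F2, as a mixture of epimers at the new flavanone carbon, which is of no consequence. Aerobic dehydrogenation (Pd(OCOCF3)2, DMSO, O2 1 atm, EtOAc, 60 °C) should then aromatise ring C and come back to the route at 18.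

Step 7. The process at risk is competing activation of the para C–Br bond, silyl migration to the secondary oxygen, or sluggish arylation of the hindered secondary alkoxide. The fallback inverts the roles at the closing bond, with the arene oxygen as nucleophile and the benzylic carbon as electrophile. Setting out from 13, chelation-directed bromine–magnesium exchange at the bromine ortho to the ether oxygen (iPrMgCl·LiCl, 2.2 equiv, THF, −15 °C), B(OMe)3 and oxidation (H2O2, NaOH) should give the phenol (1R,2R)-2-(4-bromo-2-hydroxy-6-methoxyphenoxy)-1-[3-methoxy-4-(methoxymethoxy)phenyl]-3-[(triisopropylsilyl)oxy]propan-1-ol F3. Catalytic camphorsulfonic acid (CH2Cl2, 0 °C) should ionise the para-alkoxybenzylic alcohol, and capture of the cation by the phenol should close the dioxane ring in the diequatorial trans sense, coming back to the route at 14. C2 is untouched; C3 is then set by the trans preference of the ring and no longer by retention.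

Step 10. The process at risk is incomplete loss of the primary silyl ether, or acid-induced opening of the benzylic aryl ether once the para-phenol is free. The fallback stages the deprotection without Brønsted acid. Setting out from 18, Bu4NF (THF, 0 °C) should give the primary alcohol 2-[(2R,3R)-2-(hydroxymethyl)-8-methoxy-3-[3-methoxy-4-(methoxymethoxy)phenyl]-2,3-dihydro-1,4-benzodioxin-6-yl]-5,7-bis(methoxymethoxy)-4H-chromen-4-one F4. TMSOTf with 2,2′-bipyridyl (CH2Cl2, 0 °C), then water, should cleave the three methoxymethyl ethers through their silyl ethers and arrive at 19.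

**Further compounds**

F1 | step 9 | {(2R,3R)-8-methoxy-3-[3-methoxy-4-(methoxymethoxy)phenyl]-2-{[(triisopropylsilyl)oxy]methyl}-2,3-dihydro-1,4-benzodioxin-6-yl}boronic acid | COCOc1ccc(cc1OC)[C@H]1Oc2cc(B(O)O)cc(OC)c2O[C@@H]1CO[Si](C(C)C)(C(C)C)C(C)C
F2 | step 9 | 2-[(2R,3R)-8-methoxy-3-[3-methoxy-4-(methoxymethoxy)phenyl]-2-{[(triisopropylsilyl)oxy]methyl}-2,3-dihydro-1,4-benzodioxin-6-yl]-5,7-bis(methoxymethoxy)chroman-4-one (epimers at the flavanone carbon) | COCOc1ccc(cc1OC)[C@H]1Oc2cc(C3CC(=O)c4c(OCOC)cc(OCOC)cc4O3)cc(OC)c2O[C@@H]1CO[Si](C(C)C)(C(C)C)C(C)C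
F3 | step 7 | (1R,2R)-2-(4-bromo-2-hydroxy-6-methoxyphenoxy)-1-[3-methoxy-4-(methoxymethoxy)phenyl]-3-[(triisopropylsilyl)oxy]propan-1-ol | COCOc1ccc(cc1OC)[C@@H](O)[C@H](Oc1c(O)cc(Br)cc1OC)CO[Si](C(C)C)(C(C)C)C(C)C
F4 | step 10 | 2-[(2R,3R)-2-(hydroxymethyl)-8-methoxy-3-[3-methoxy-4-(methoxymethoxy)phenyl]-2,3-dihydro-1,4-benzodioxin-6-yl]-5,7-bis(methoxymethoxy)-4H-chromen-4-one | COCOc1ccc(cc1OC)[C@H]1Oc2cc(-c3cc(=O)c4c(OCOC)cc(OCOC)cc4o3)cc(OC)c2O[C@@H]1CO
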